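**Retrosynthetic overview**
1. Late stage: phenol MOM removal; C10–Br/C11–OH from SN2 opening of a 10,11-epoxide by bromide; 15-membered ring by macrolactonization (C14–O–C(=O)Ar).
2. Cyclohexene ring (formed first): intramolecular Diels–Alder reaction of a 2-alkoxyacrylate tethered through the C10 oxygen to a trisubstituted diene. The temporary tetrahydropyran relays C10 to C7 and is then unzipped (β-iodo ether, Zn) to the exocyclic methylene and free C10–OH.
3. Diene: a 1,1-dibromoalkene coupled first with isopropenylzinc, then with the arylmethylzinc reagent.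
4. Chain: C7–C11 from (R)-5-oxotetrahydrofuran-2-carboxylic acid, C12–C15 from (S)-α-hydroxy-γ-butyrolactone, joined by a Felkin–Anh addition that sets C11.
5. Ring order: cyclohexene (with temporary tetrahydropyran) → oxirane → macrolactone.

Assumption: 5 and 9 are bought as single enantiomers (9 is the lactone acid obtained from D-glutamic acid).
Locants: C1 benzylic CH2; C2 ring carbon bearing it; C3 ring C–Me; C4, C5 ring CH2; C6 ring carbon bearing the exocyclic CH2 (C6a); C7 ring CH; C8, C9 CH2; C10 CHBr; C11 C(Me)OH; C12, C13 CH2; C14 CH–O(ester); C15 CMe2OH. Target: 7S, 10R, 11S, 14S.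

**Step 1**
Reactants: 1 methyl 3-formyl-4-hydroxybenzoate
Product: 2 methyl 3-formyl-4-(methoxymethoxy)benzoate
Conditions: MOMCl, i-Pr2NEt, CH2Cl2, 0 °C to rt
Reagents that add atoms: chloromethyl methyl ether, COCCl
Why: O-alkylation of the phenol gives a MOM ether that tolerates the later hydride, organozinc, Pd and hydroxide steps.

**Step 2**
Reactants: 2 methyl 3-formyl-4-(methoxymethoxy)benzoate
Product: 3 methyl 3-(hydroxymethyl)-4-(methoxymethoxy)benzoate
Conditions: NaBH4, MeOH, 0 °C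
Reagents that add atoms: none
Why: Borohydride reduction takes the aldehyde and leaves the benzoate ester untouched.

**Step 3**
Reactants: 3 methyl 3-(hydroxymethyl)-4-(methoxymethoxy)benzoate
Product: 4 methyl 3-(bromomethyl)-4-(methoxymethoxy)benzoate
Conditions: CBr4, PPh3, CH2Cl2, 0 °C
Reagents that add atoms: carbon tetrabromide, BrC(Br)(Br)Br
Why: Appel bromination converts the benzylic alcohol under neutral conditions that spare the MOM acetal.

**Step 4**
Reactants: 5 (S)-3-hydroxydihydrofuran-2(3H)-one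
Product: 6 (3S)-4-methylpentane-1,3,4-triol
Conditions: MeMgBr (3.5 equiv), THF, 0 °C to rt; aq. NH4Cl
Reagents that add atoms: methylmagnesium bromide, C[Mg]Br
Why: Double Grignard addition to the lactone carbonyl builds the C15 carbinol, and the purchased stereocentre (future C14) is not touched.

**Step 5**
Reactants: 6 (3S)-4-methylpentane-1,3,4-triol
Product: 7 2-[(4S)-2,2,5,5-tetramethyl-1,3-dioxolan-4-yl]ethan-1-ol
Conditions: Me2C(OMe)2, PPTS (cat.), CH2Cl2, rt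
Reagents that add atoms: 2,2-dimethoxypropane, COC(C)(C)OC
Why: Acetalization under equilibrating conditions gives the five-membered 1,2-acetonide, which is favoured over the 1,3-dioxane, and leaves the primary alcohol free.

**Step 6**
Reactants: 7 2-[(4S)-2,2,5,5-tetramethyl-1,3-dioxolan-4-yl]ethan-1-ol
Product: 8 (4S)-4-(2-iodoethyl)-2,2,5,5-tetramethyl-1,3-dioxolane
Conditions: I2, PPh3, imidazole, CH2Cl2, 0 °C to rt
Reagents that add atoms: iodine, II
Why: Appel-type (Garegg) iodination of the primary alcohol proceeds by SN2 away from the stereocentre.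

**Step 7**
Reactants: 9 (2R)-5-oxotetrahydrofuran-2-carboxylic acid
Product: 11 (5R)-5-acetyldihydrofuran-2(3H)-one, via acid chloride 10 (not isolated)
Conditions: (COCl)2, DMF (cat.), CH2Cl2, rt; then Me2CuLi, Et2O, −78 °C
Reagents that add atoms: lithium dimethylcuprate, [Li+].C[Cu-]C
Why: Cuprate acylation of the acid chloride stops at the methyl ketone and does not touch the lactone or the α-oxygenated stereocentre (future C10).

**Step 8**
Reactants: 8 (4S)-4-(2-iodoethyl)-2,2,5,5-tetramethyl-1,3-dioxolane; 11 (5R)-5-acetyldihydrofuran-2(3H)-one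
Product: 13 (5R)-5-{(2S)-2-hydroxy-4-[(4S)-2,2,5,5-tetramethyl-1,3-dioxolan-4-yl]butan-2-yl}dihydrofuran-2(3H)-one, via alkylmagnesium iodide 12 (not isolated)
Conditions: Mg, THF, rt; then 11, THF, −78 °C
Reagents that add atoms: none
Why: Grignard addition to the ketone (faster than to the lactone) under polar Felkin–Anh control, with the lactone C–O bond anti to the nucleophile and attack past H, sets C11 as S from the purchased C10 centre.

**Step 9**
Reactants: 13 (5R)-5-{(2S)-2-hydroxy-4-[(4S)-2,2,5,5-tetramethyl-1,3-dioxolan-4-yl]butan-2-yl}dihydrofuran-2(3H)-one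
Product: 14 (5R)-5-{(2S)-4-[(4S)-2,2,5,5-tetramethyl-1,3-dioxolan-4-yl]-2-(triethylsilyloxy)butan-2-yl}dihydrofuran-2(3H)-one
Conditions: TESOTf, 2,6-lutidine, CH2Cl2, −78 to 0 °C
Reagents that add atoms: triethylsilyl trifluoromethanesulfonate, CC[Si](CC)(CC)OS(=O)(=O)C(F)(F)F
Why: Silylation of the tertiary alcohol leaves C10–OH as the only free hydroxyl once the lactone is opened.

**Step 10**
Reactants: 14 (5R)-5-{(2S)-4-[(4S)-2,2,5,5-tetramethyl-1,3-dioxolan-4-yl]-2-(triethylsilyloxy)butan-2-yl}dihydrofuran-2(3H)-one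
Product: 16 (5R,6S)-1,1-dibromo-6-methyl-8-[(4S)-2,2,5,5-tetramethyl-1,3-dioxolan-4-yl]-6-(triethylsilyloxy)oct-1-en-5-ol, via lactol 15 (not isolated)
Conditions: i-Bu2AlH, CH2Cl2, −78 °C; then [Ph3PCHBr2]Br, t-BuOK, THF, 0 °C to rt
Reagents that add atoms: (dibromomethyl)triphenylphosphonium bromide, BrC(Br)[P+](c1ccccc1)(c1ccccc1)c1ccccc1.[Br-]
Why: Half-reduction to the lactol and Wittig-type dibromomethylenation of its open aldehyde form give the 1,1-dibromoalkene (C7=C2) and release C10–OH without touching a stereocentre.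

**Step 11**
Reactants: 16 (5R,6S)-1,1-dibromo-6-methyl-8-[(4S)-2,2,5,5-tetramethyl-1,3-dioxolan-4-yl]-6-(triethylsilyloxy)oct-1-en-5-ol
Product: 17 methyl 2-{[(5R,6S)-1,1-dibromo-6-methyl-8-[(4S)-2,2,5,5-tetramethyl-1,3-dioxolan-4-yl]-6-(triethylsilyloxy)oct-1-en-5-yl]oxy}-2-(dimethoxyphosphoryl)acetate (epimers at the new CH)
Conditions: (MeO)2P(O)C(N2)CO2Me, Rh2(OAc)4 (2 mol%), benzene, 80 °C
Reagents that add atoms: methyl 2-diazo-2-(dimethoxyphosphoryl)acetate, COC(=O)C(=[N+]=[N-])P(=O)(OC)OC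
Why: Rhodium-carbenoid O–H insertion etherifies the hindered secondary alcohol with retention at C10; the electron-poor dibromoalkene is inert to cyclopropanation.

**Step 12**
Reactants: 17 methyl 2-{[(5R,6S)-1,1-dibromo-6-methyl-8-[(4S)-2,2,5,5-tetramethyl-1,3-dioxolan-4-yl]-6-(triethylsilyloxy)oct-1-en-5-yl]oxy}-2-(dimethoxyphosphoryl)acetate
Product: 18 methyl 2-{[(5R,6S)-1,1-dibromo-6-methyl-8-[(4S)-2,2,5,5-tetramethyl-1,3-dioxolan-4-yl]-6-(triethylsilyloxy)oct-1-en-5-yl]oxy}prop-2-enoate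
Conditions: aq. HCHO, K2CO3, THF–H2O, rt
Reagents that add atoms: formaldehyde, C=O
Why: Horner–Wadsworth–Emmons methylenation gives the 2-alkoxyacrylate dienophile (C5=C6 with C6a as the ester carbon) under base too mild to dehydrobrominate the dibromoalkene.

**Step 13**
Reactants: 18 methyl 2-{[(5R,6S)-1,1-dibromo-6-methyl-8-[(4S)-2,2,5,5-tetramethyl-1,3-dioxolan-4-yl]-6-(triethylsilyloxy)oct-1-en-5-yl]oxy}prop-2-enoate; 4 methyl 3-(bromomethyl)-4-(methoxymethoxy)benzoate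
Product: 21 methyl 3-[(2E,6R,7S)-6-[(3-methoxy-3-oxoprop-1-en-2-yl)oxy]-7-methyl-2-(prop-1-en-2-yl)-9-[(4S)-2,2,5,5-tetramethyl-1,3-dioxolan-4-yl]-7-(triethylsilyloxy)non-2-en-1-yl]-4-(methoxymethoxy)benzoate, via bromodiene 19 (not isolated), via benzylzinc bromide 20 (not isolated)
Conditions: CH2=C(Me)ZnBr, PdCl2(DPEphos) (5 mol%), THF, 0 °C to rt; then 20 (from 4, Zn, LiCl, THF), Pd(t-Bu3P)2 (5 mol%), rt
Reagents that add atoms: isopropenylzinc bromide, CC(=C)[Zn]Br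
Why: Two Negishi couplings: the bromide trans to the chain reacts first with the alkenylzinc, then the remaining bromide is benzylated with retention. This fixes the diene geometry (chain cis to CH2Ar, trans to isopropenyl) needed for the cycloaddition.

**Step 14**
Reactants: 21 methyl 3-[(2E,6R,7S)-6-[(3-methoxy-3-oxoprop-1-en-2-yl)oxy]-7-methyl-2-(prop-1-en-2-yl)-9-[(4S)-2,2,5,5-tetramethyl-1,3-dioxolan-4-yl]-7-(triethylsilyloxy)non-2-en-1-yl]-4-(methoxymethoxy)benzoate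
Product: 22 methyl (2R,4aR)-5-{[5-(methoxycarbonyl)-2-(methoxymethoxy)phenyl]methyl}-6-methyl-2-{(2S)-4-[(4S)-2,2,5,5-tetramethyl-1,3-dioxolan-4-yl]-2-(triethylsilyloxy)butan-2-yl}-3,4,4a,7,8,8a-hexahydro-2H-chromene-8a-carboxylate (both C8a epimers)
Conditions: toluene (5 mM), BHT, 120 °C
Reagents that add atoms: none
Why: Intramolecular Diels–Alder cycloaddition: the C8–C9–C10–O tether forces C6 onto C7 and C5 onto C4 and folds as a chair with the bulky C11 group and the diene equatorial. Only one diene face is reached, so C7 is set from C10 (S in the target's sense) in both ring-fusion isomers, whose C6 centre is erased in step 17.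

**Step 15**
Reactants: 22 methyl (2R,4aR)-5-{[5-(methoxycarbonyl)-2-(methoxymethoxy)phenyl]methyl}-6-methyl-2-{(2S)-4-[(4S)-2,2,5,5-tetramethyl-1,3-dioxolan-4-yl]-2-(triethylsilyloxy)butan-2-yl}-3,4,4a,7,8,8a-hexahydro-2H-chromene-8a-carboxylate
Product: 23 methyl 3-{[(2R,4aR)-8a-(hydroxymethyl)-6-methyl-2-{(2S)-4-[(4S)-2,2,5,5-tetramethyl-1,3-dioxolan-4-yl]-2-(triethylsilyloxy)butan-2-yl}-3,4,4a,7,8,8a-hexahydro-2H-chromen-5-yl]methyl}-4-(methoxymethoxy)benzoate (C8a epimers)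
Conditions: LiBH4, THF–MeOH, 0 °C to rt
Reagents that add atoms: none
Why: Borohydride reduction is chemoselective for the α-alkoxy ester, which is activated by the adjacent oxygen, over the electron-rich 4-alkoxybenzoate.

**Step 16**
Reactants: 23 methyl 3-{[(2R,4aR)-8a-(hydroxymethyl)-6-methyl-2-{(2S)-4-[(4S)-2,2,5,5-tetramethyl-1,3-dioxolan-4-yl]-2-(triethylsilyloxy)butan-2-yl}-3,4,4a,7,8,8a-hexahydro-2H-chromen-5-yl]methyl}-4-(methoxymethoxy)benzoate
Product: 24 methyl 3-{[(2R,4aR)-8a-(iodomethyl)-6-methyl-2-{(2S)-4-[(4S)-2,2,5,5-tetramethyl-1,3-dioxolan-4-yl]-2-(triethylsilyloxy)butan-2-yl}-3,4,4a,7,8,8a-hexahydro-2H-chromen-5-yl]methyl}-4-(methoxymethoxy)benzoate (C8a epimers)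
Conditions: I2, PPh3, imidazole, toluene, 90 °C
Reagents that add atoms: iodine, II
Why: Garegg (Appel-type) iodination of the primary alcohol; the neopentyl-like position next to a ring oxygen needs heat, as for hydroxymethyl groups on the anomeric carbon of ketopyranoses.

**Step 17**
Reactants: 24 methyl 3-{[(2R,4aR)-8a-(iodomethyl)-6-methyl-2-{(2S)-4-[(4S)-2,2,5,5-tetramethyl-1,3-dioxolan-4-yl]-2-(triethylsilyloxy)butan-2-yl}-3,4,4a,7,8,8a-hexahydro-2H-chromen-5-yl]methyl}-4-(methoxymethoxy)benzoate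
Product: 25 methyl 3-{[(6S)-6-{(3R,4S)-3-hydroxy-4-methyl-6-[(4S)-2,2,5,5-tetramethyl-1,3-dioxolan-4-yl]-4-(triethylsilyloxy)hexyl}-2-methyl-5-methylidenecyclohex-1-en-1-yl]methyl}-4-(methoxymethoxy)benzoate
Conditions: Zn dust, NH4Cl, EtOH–THF, reflux
Reagents that add atoms: none
Why: Zinc insertion into C–I and β-elimination of the ring alkoxide (Boord/Vasella-type reductive fragmentation) opens the tetrahydropyran regiospecifically to the exocyclic methylene and the free (10R)-alcohol; C7 is unaffected.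

**Step 18**
Reactants: 25 methyl 3-{[(6S)-6-{(3R,4S)-3-hydroxy-4-methyl-6-[(4S)-2,2,5,5-tetramethyl-1,3-dioxolan-4-yl]-4-(triethylsilyloxy)hexyl}-2-methyl-5-methylidenecyclohex-1-en-1-yl]methyl}-4-(methoxymethoxy)benzoate
Product: 27 methyl 3-{[(6S)-6-[(3R,4S,7S)-4,7,8-trihydroxy-4,8-dimethyl-3-(methylsulfonyloxy)nonyl]-2-methyl-5-methylidenecyclohex-1-en-1-yl]methyl}-4-(methoxymethoxy)benzoate, via mesylate 26 (not isolated)
Conditions: MsCl, Et3N, CH2Cl2, 0 °C; then AcOH–THF–H2O (3:1:1), 45 °C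
Reagents that add atoms: methanesulfonyl chloride, CS(=O)(=O)Cl
Why: Sulfonylation of the only free hydroxyl (C10, retention) followed by mild acid hydrolysis of the acetonide and the TES ether; the mesylate, MOM ether and skipped diene survive weak acid.

**Step 19**
Reactants: 27 methyl 3-{[(6S)-6-[(3R,4S,7S)-4,7,8-trihydroxy-4,8-dimethyl-3-(methylsulfonyloxy)nonyl]-2-methyl-5-methylidenecyclohex-1-en-1-yl]methyl}-4-(methoxymethoxy)benzoate
Product: 28 3-{[(6S)-6-{2-[(2S,3S)-3-[(3S)-3,4-dihydroxy-4-methylpentyl]-3-methyloxiran-2-yl]ethyl}-2-methyl-5-methylidenecyclohex-1-en-1-yl]methyl}-4-(methoxymethoxy)benzoic acid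
Conditions: LiOH, THF–MeOH–H2O, rt; phosphate work-up to pH 5
Reagents that add atoms: lithium hydroxide, [Li+].[OH-]
Why: Saponification of the benzoate, and intramolecular Williamson closure of the epoxide by the C11 alkoxide (inversion at C10 to 10S, C11 unchanged), which masks both C10 and C11 oxygens before ring closure.

**Step 20**
Reactants: 28 3-{[(6S)-6-{2-[(2S,3S)-3-[(3S)-3,4-dihydroxy-4-methylpentyl]-3-methyloxiran-2-yl]ethyl}-2-methyl-5-methylidenecyclohex-1-en-1-yl]methyl}-4-(methoxymethoxy)benzoic acid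
Product: 29 MOM-protected (7S,10S,11S,14S)-10,11-epoxy macrolactone (target skeleton with an oxirane across C10–C11 in place of Br and OH; C15–OH free)
Conditions: MNBA, DMAP, CH2Cl2 (1 mM, slow addition), rt
Reagents that add atoms: none
Why: Shiina macrolactonization under high dilution acylates the only secondary alcohol (C14–OH, retention) to close the 15-membered ring; the tertiary C15–OH and the epoxide are inert.

**Step 21**
Reactants: 29 MOM-protected (7S,10S,11S,14S)-10,11-epoxy macrolactone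
Product: 30 O-methoxymethyl ether of the target (7S,10R,11S,14S)
Conditions: Li2NiBr4, THF, 0 °C to rt
Reagents that add atoms: dilithium tetrabromonickelate, [Li+].[Li+].Br[Ni-2](Br)(Br)Br
Why: SN2 opening of the trisubstituted epoxide by bromide at the secondary carbon C10 with inversion gives the (10R)-bromide and the (11S) tertiary alcohol; no base is present to re-close the bromohydrin.

**Step 22**
Reactants: 30 O-methoxymethyl ether of the target
Product: 31 target CNP0343566.2 (7S,10R,11S,14S)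
Conditions: ZnBr2, n-PrSH, CH2Cl2, 0 °C
Reagents that add atoms: none
Why: Lewis acid–thiol cleavage of the aryl MOM acetal is fast and mild enough for the bromohydrin, the tertiary alcohols and the skipped diene.

**Compound list**
1 | methyl 3-formyl-4-hydroxybenzoate | COC(=O)c1ccc(O)c(C=O)c1 | starting material
2 | methyl 3-formyl-4-(methoxymethoxy)benzoate | COCOc1ccc(cc1C=O)C(=O)OC | intermediate
3 | methyl 3-(hydroxymethyl)-4-(methoxymethoxy)benzoate | COCOc1ccc(cc1CO)C(=O)OC | intermediate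
4 | methyl 3-(bromomethyl)-4-(methoxymethoxy)benzoate | COCOc1ccc(cc1CBr)C(=O)OC | intermediate
5 | (S)-3-hydroxydihydrofuran-2(3H)-one | O=C1OCC[C@@H]1O | starting material
6 | (3S)-4-methylpentane-1,3,4-triol | OCC[C@H](O)C(C)(C)O | intermediate
7 | 2-[(4S)-2,2,5,5-tetramethyl-1,3-dioxolan-4-yl]ethan-1-ol | OCC[C@@H]1OC(C)(C)OC1(C)C | intermediate
8 | (4S)-4-(2-iodoethyl)-2,2,5,5-tetramethyl-1,3-dioxolane | ICC[C@@H]1OC(C)(C)OC1(C)C | intermediate
9 | (2R)-5-oxotetrahydrofuran-2-carboxylic acid | OC(=O)[C@H]1CCC(=O)O1 | starting material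
10 | (2R)-5-oxotetrahydrofuran-2-carbonyl chloride | ClC(=O)[C@H]1CCC(=O)O1 | intermediate
11 | (5R)-5-acetyldihydrofuran-2(3H)-one | CC(=O)[C@H]1CCC(=O)O1 | intermediate
12 | {2-[(4S)-2,2,5,5-tetramethyl-1,3-dioxolan-4-yl]ethyl}magnesium iodide | I[Mg]CC[C@@H]1OC(C)(C)OC1(C)C | intermediate
13 | (5R)-5-{(2S)-2-hydroxy-4-[(4S)-2,2,5,5-tetramethyl-1,3-dioxolan-4-yl]butan-2-yl}dihydrofuran-2(3H)-one | O=C1CC[C@@H](O1)[C@@](C)(O)CC[C@@H]1OC(C)(C)OC1(C)C | intermediate
14 | (5R)-5-{(2S)-4-[(4S)-2,2,5,5-tetramethyl-1,3-dioxolan-4-yl]-2-(triethylsilyloxy)butan-2-yl}dihydrofuran-2(3H)-one | O=C1CC[C@@H](O1)[C@@](C)(O[Si](CC)(CC)CC)CC[C@@H]1OC(C)(C)OC1(C)C | intermediate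
15 | (5R)-5-{(2S)-4-[(4S)-2,2,5,5-tetramethyl-1,3-dioxolan-4-yl]-2-(triethylsilyloxy)butan-2-yl}tetrahydrofuran-2-ol (anomers) | OC1CC[C@@H](O1)[C@@](C)(O[Si](CC)(CC)CC)CC[C@@H]1OC(C)(C)OC1(C)C | intermediate
16 | (5R,6S)-1,1-dibromo-6-methyl-8-[(4S)-2,2,5,5-tetramethyl-1,3-dioxolan-4-yl]-6-(triethylsilyloxy)oct-1-en-5-ol | BrC(Br)=CCC[C@@H](O)[C@@](C)(O[Si](CC)(CC)CC)CC[C@@H]1OC(C)(C)OC1(C)C | intermediate
17 | methyl 2-{[(5R,6S)-1,1-dibromo-6-methyl-8-[(4S)-2,2,5,5-tetramethyl-1,3-dioxolan-4-yl]-6-(triethylsilyloxy)oct-1-en-5-yl]oxy}-2-(dimethoxyphosphoryl)acetate | BrC(Br)=CCC[C@@H](OC(C(=O)OC)P(=O)(OC)OC)[C@@](C)(O[Si](CC)(CC)CC)CC[C@@H]1OC(C)(C)OC1(C)C | intermediate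
18 | methyl 2-{[(5R,6S)-1,1-dibromo-6-methyl-8-[(4S)-2,2,5,5-tetramethyl-1,3-dioxolan-4-yl]-6-(triethylsilyloxy)oct-1-en-5-yl]oxy}prop-2-enoate | BrC(Br)=CCC[C@@H](OC(=C)C(=O)OC)[C@@](C)(O[Si](CC)(CC)CC)CC[C@@H]1OC(C)(C)OC1(C)C | intermediate
19 | methyl 2-{[(3Z,7R,8S)-3-bromo-2,8-dimethyl-10-[(4S)-2,2,5,5-tetramethyl-1,3-dioxolan-4-yl]-8-(triethylsilyloxy)deca-1,3-dien-7-yl]oxy}prop-2-enoate | CC(=C)/C(Br)=C/CC[C@@H](OC(=C)C(=O)OC)[C@@](C)(O[Si](CC)(CC)CC)CC[C@@H]1OC(C)(C)OC1(C)C | intermediate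
20 | {[5-(methoxycarbonyl)-2-(methoxymethoxy)phenyl]methyl}zinc bromide | COCOc1ccc(cc1C[Zn]Br)C(=O)OC | intermediate
21 | methyl 3-[(2E,6R,7S)-6-[(3-methoxy-3-oxoprop-1-en-2-yl)oxy]-7-methyl-2-(prop-1-en-2-yl)-9-[(4S)-2,2,5,5-tetramethyl-1,3-dioxolan-4-yl]-7-(triethylsilyloxy)non-2-en-1-yl]-4-(methoxymethoxy)benzoate | CC(=C)/C(Cc1cc(ccc1OCOC)C(=O)OC)=C/CC[C@@H](OC(=C)C(=O)OC)[C@@](C)(O[Si](CC)(CC)CC)CC[C@@H]1OC(C)(C)OC1(C)C | intermediate
22 | methyl (2R,4aR)-5-{[5-(methoxycarbonyl)-2-(methoxymethoxy)phenyl]methyl}-6-methyl-2-{(2S)-4-[(4S)-2,2,5,5-tetramethyl-1,3-dioxolan-4-yl]-2-(triethylsilyloxy)butan-2-yl}-3,4,4a,7,8,8a-hexahydro-2H-chromene-8a-carboxylate (C8a epimers) | COC(=O)C12CCC(C)=C(Cc3cc(ccc3OCOC)C(=O)OC)[C@H]1CC[C@@H](O2)[C@@](C)(O[Si](CC)(CC)CC)CC[C@@H]1OC(C)(C)OC1(C)C | intermediate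
23 | methyl 3-{[(2R,4aR)-8a-(hydroxymethyl)-6-methyl-2-{(2S)-4-[(4S)-2,2,5,5-tetramethyl-1,3-dioxolan-4-yl]-2-(triethylsilyloxy)butan-2-yl}-3,4,4a,7,8,8a-hexahydro-2H-chromen-5-yl]methyl}-4-(methoxymethoxy)benzoate (C8a epimers) | OCC12CCC(C)=C(Cc3cc(ccc3OCOC)C(=O)OC)[C@H]1CC[C@@H](O2)[C@@](C)(O[Si](CC)(CC)CC)CC[C@@H]1OC(C)(C)OC1(C)C | intermediate
24 | methyl 3-{[(2R,4aR)-8a-(iodomethyl)-6-methyl-2-{(2S)-4-[(4S)-2,2,5,5-tetramethyl-1,3-dioxolan-4-yl]-2-(triethylsilyloxy)butan-2-yl}-3,4,4a,7,8,8a-hexahydro-2H-chromen-5-yl]methyl}-4-(methoxymethoxy)benzoate (C8a epimers) | ICC12CCC(C)=C(Cc3cc(ccc3OCOC)C(=O)OC)[C@H]1CC[C@@H](O2)[C@@](C)(O[Si](CC)(CC)CC)CC[C@@H]1OC(C)(C)OC1(C)C | intermediate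
25 | methyl 3-{[(6S)-6-{(3R,4S)-3-hydroxy-4-methyl-6-[(4S)-2,2,5,5-tetramethyl-1,3-dioxolan-4-yl]-4-(triethylsilyloxy)hexyl}-2-methyl-5-methylidenecyclohex-1-en-1-yl]methyl}-4-(methoxymethoxy)benzoate | C=C1CCC(C)=C(Cc2cc(ccc2OCOC)C(=O)OC)[C@H]1CC[C@@H](O)[C@@](C)(O[Si](CC)(CC)CC)CC[C@@H]1OC(C)(C)OC1(C)C | intermediate
26 | methyl 3-{[(6S)-6-{(3R,4S)-4-methyl-3-(methylsulfonyloxy)-6-[(4S)-2,2,5,5-tetramethyl-1,3-dioxolan-4-yl]-4-(triethylsilyloxy)hexyl}-2-methyl-5-methylidenecyclohex-1-en-1-yl]methyl}-4-(methoxymethoxy)benzoate | C=C1CCC(C)=C(Cc2cc(ccc2OCOC)C(=O)OC)[C@H]1CC[C@@H](OS(C)(=O)=O)[C@@](C)(O[Si](CC)(CC)CC)CC[C@@H]1OC(C)(C)OC1(C)C | intermediate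
27 | methyl 3-{[(6S)-6-[(3R,4S,7S)-4,7,8-trihydroxy-4,8-dimethyl-3-(methylsulfonyloxy)nonyl]-2-methyl-5-methylidenecyclohex-1-en-1-yl]methyl}-4-(methoxymethoxy)benzoate | C=C1CCC(C)=C(Cc2cc(ccc2OCOC)C(=O)OC)[C@H]1CC[C@@H](OS(C)(=O)=O)[C@@](C)(O)CC[C@H](O)C(C)(C)O | intermediate
28 | 3-{[(6S)-6-{2-[(2S,3S)-3-[(3S)-3,4-dihydroxy-4-methylpentyl]-3-methyloxiran-2-yl]ethyl}-2-methyl-5-methylidenecyclohex-1-en-1-yl]methyl}-4-(methoxymethoxy)benzoic acid | C=C1CCC(C)=C(Cc2cc(ccc2OCOC)C(=O)O)[C@H]1CC[C@@H]1O[C@@]1(C)CC[C@H](O)C(C)(C)O | intermediate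
29 | MOM-protected (7S,10S,11S,14S)-10,11-epoxy macrolactone (15-membered benzoate of C14–OH; C15–OH free) | C=C1CCC(C)=C2Cc3cc(ccc3OCOC)C(=O)O[C@H](C(C)(C)O)CC[C@]4(C)O[C@H]4CC[C@@H]12 | intermediate
30 | O-methoxymethyl ether of the target (7S,10R,11S,14S) | C=C1CCC(C)=C2Cc3cc(ccc3OCOC)C(=O)O[C@H](C(C)(C)O)CC[C@](C)(O)[C@H](Br)CC[C@@H]12 | intermediate
31 | CNP0343566.2 (7S,10R,11S,14S) | C=C1CCC(C)=C2Cc3cc(ccc3O)C(=O)O[C@H](C(C)(C)O)CC[C@](C)(O)[C@H](Br)CC[C@@H]12 | target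

**Total step count:** 22. **Longest linear sequence:** 18 steps (5 → 31 through steps 4–6 and 8–22).

**Three steps most likely to fail**

Step 14 (tethered cycloaddition). The fully substituted diene may react slowly or give mixed facial selectivity. Fallback, setting out from 19 and returning at 22: stop step 13 after the first coupling and isolate bromodiene 19. Run the cycloaddition on this less hindered 2-bromodiene (toluene, 120 °C) to the bromo cycloadduct methyl (2R,4aS)-5-bromo-6-methyl-2-{(2S)-4-[(4S)-2,2,5,5-tetramethyl-1,3-dioxolan-4-yl]-2-(triethylsilyloxy)butan-2-yl}-3,4,4a,7,8,8a-hexahydro-2H-chromene-8a-carboxylate F2. Then attach the arylmethyl group to the ring vinyl bromide by Negishi coupling with 20 (Pd(t-Bu3P)2) to reach 22.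

Step 8 (C11 by Felkin–Anh addition). A lactone oxygen is a weak director, and partial chelation would erode or reverse the selectivity. Fallback, setting out from 10 and 12 and returning at 13: reverse the order of the two C–C bond formations. Acylate alkylmagnesium iodide 12 with acid chloride 10 (CuI cat., THF, −78 °C) to the chain ketone (5R)-5-{4-[(4S)-2,2,5,5-tetramethyl-1,3-dioxolan-4-yl]butanoyl}dihydrofuran-2(3H)-one F1, then add MeMgBr. For a given facial bias the two orders give opposite C11 epimers, so if chelation dominates in practice this order delivers the (11S) carbinol 13.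

Step 21 (bromide opening of the macrocyclic epoxide). The free C15–OH could attack C11 instead, giving a tetrahydropyran. Fallback, setting out from 29 and returning at 30: cap C15–OH with N-(trimethylsilyl)imidazole to give the C15 trimethylsilyl ether of 29 F3. Open the epoxide with Li2NiBr4 to the C15 trimethylsilyl ether of 30 F4, and remove the silyl group with citric acid in MeOH to reach 30.

**Further compounds**
F1 | step 8 | (5R)-5-{4-[(4S)-2,2,5,5-tetramethyl-1,3-dioxolan-4-yl]butanoyl}dihydrofuran-2(3H)-one | O=C1CC[C@@H](O1)C(=O)CC[C@@H]1OC(C)(C)OC1(C)C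
F2 | step 14 | methyl (2R,4aS)-5-bromo-6-methyl-2-{(2S)-4-[(4S)-2,2,5,5-tetramethyl-1,3-dioxolan-4-yl]-2-(triethylsilyloxy)butan-2-yl}-3,4,4a,7,8,8a-hexahydro-2H-chromene-8a-carboxylate (C8a epimers) | COC(=O)C12CCC(C)=C(Br)[C@H]1CC[C@@H](O2)[C@@](C)(O[Si](CC)(CC)CC)CC[C@@H]1OC(C)(C)OC1(C)C
F3 | step 21 | C15 trimethylsilyl ether of 29 | C=C1CCC(C)=C2Cc3cc(ccc3OCOC)C(=O)O[C@H](C(C)(C)O[Si](C)(C)C)CC[C@]4(C)O[C@H]4CC[C@@H]12
F4 | step 21 | C15 trimethylsilyl ether of 30 | C=C1CCC(C)=C2Cc3cc(ccc3OCOC)C(=O)O[C@H](C(C)(C)O[Si](C)(C)C)CC[C@](C)(O)[C@H](Br)CC[C@@H]12
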